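The earlier runs and the new flask stem from a simulated flask on assumed constants; scatter was added.

Read at 10.0 h, the teal and green runs are what this bench note stands on.

| setting | teal | green | Monday's | Saturday's |
|---|---|---|---|---|
| starting material | 0.10 M (fed, over 6.0 h) | 0.10 M (fed, over 6.0 h) | 0.10 M (fed, over 6.0 h) | 0.10 M |
| second substrate | 0.50 equiv | 0.50 equiv | 0.500 equiv | 0.500 equiv |
| enzyme | 0.008 mol% | 0.022 mol% | 0.01 mol% | 0.03 mol% |
| remark | run made earlier; the fed solution adds 1.0 times the starting volume | run made earlier; the fed solution adds 1.0 times the starting volume | the fed solution adds 1.0 times the starting volume | everything together at the start, the whole solution of starting material included, so that from the start the volume is larger by 1.0 times the starting volume |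
| time |  |  | 10 h | 10 h |

- teal (time / h: target / %, starting material / %): 0.833: 0.7, 13.0; 1.33: 1.6, 22.1; 2.00: 1.8, 30.4; 4.00: 7.1, 58.5; 6.00: 10.4, 82.9; 10.0: 21.3, 66.6
- green (time / h: target / %, starting material / %): 0.833: 1.8, 12.1; 1.33: 2.5, 18.8; 2.00: 6.5, 27.6; 4.00: 15.3, 49.0; 6.00: 27.8, 67.5; 10.0: 48.2, 42.2

(readings scatter by 0.5 percentage points)

- amounts are per litre of the starting volume; all of the dose is in the solution fed
- the numbers in the tables scatter by 0.5 percentage points (one standard deviation)
- percentages count the whole charge, also what has not yet gone in

1. the flask that ends with the higher amount of target, in percent of the starting material charged, or "neither" when 2 percentage points or less lies between them (Monday's / Saturday's / neither)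
2. final target, as a percentage of the starting material charged, in Monday's
3. final target, as a percentage of the starting material charged, in Saturday's

1. Teal and green stand at full volume once the feed ends at 6.0 h, as Saturday's does from the start. Target gained per hour over mean starting material gives a pseudo-first-order constant. Scaled by loading to Saturday's, teal gives 0.137 /h and green 0.127 /h; the mean is k = 0.132 /h.

2. Green's target reached 48.2% on 0.50 equiv of second substrate, a reading that does not test a one-to-one cap; this reckoning sets no cap, and that is its assumption.

3. Target plus starting material falls after the feed, at 0.0181 /h in teal and 0.0223 /h in green; the mean is a loss constant L = 0.0202 /h.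

4. The time constant of consumption, τ = 1/(k + L), is 6.58 h for Saturday's. Target at time t is then k·τ·(1 − exp(−t/τ)), which gives 67.7% at 10 h.

5. Monday's, interpolated between teal and green, gives 25.1%.

6. Saturday's should not be stopped early: at 10 h this reckoning still leaves 21.9% of the starting material.

The forecast picks Saturday's, with 26.5% for Monday's and 49.5% for Saturday's, holding that “0.50 equiv should cap target”. This reckoning differs from it on Saturday's.

The flasks end at 26.4% in Monday's and 68.5% in Saturday's, so the higher is Saturday's. In Saturday's at 5.00 h, second substrate stood at 0% of its own charge and target at 45.7%, and target went on rising. The same τ gives 46.2% for that time.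

    2 complex B ⇌ resting dimer (K = 24000 /M, k = 1.79 × 10⁵ /M/h)
    complex A → enzyme + target (k = 2340 /h)
    complex B → enzyme + second product (k = 1.80 × 10⁵ /h)
    starting material → uncatalysed product (k = 0.0199 /h)
    second substrate + enzyme ⇌ complex B (K = 495 /M, k = 1.29 × 10⁷ /M/h)
    starting material + enzyme ⇌ complex A (K = 4.30 /M, k = 1.58 × 10⁶ /M/h)

The neighbour with 0.051 mol% of enzyme has k = 0.224 /h and τ = 4.10 h, which gives 83.8%. The computed flask gives 84.9%.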